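4.20 is the number to carry: the equilibrium constant of the binding step times the saturation concentration, which I call the hold ratio. It is the target per substrate that this pre-equilibrium keeps while dissolved gas stands at saturation.

    gas phase ⇌ dissolved gas, rate k1*(csat - [dissolved gas]) (k1 = 0.0151 s⁻¹, csat = 10 mM)
    substrate + dissolved gas ⇌ target (K2 = 420 M⁻¹, k2 = 18.5 M⁻¹ s⁻¹)
    substrate + target → side product (k3 = 0.348 M⁻¹ s⁻¹)
    substrate ⇌ dormant form (K4 = 1.14, k4 = 0.00137 s⁻¹)

substrate 20 mM; gas phase 10 mM (held); time 8.0 min

- in percentages every species weighs as the substrate in it: one side product counts as two
- at the start none of the gas is dissolved
- run time (flask): 8.0 min

- how much target there is at 8.0 min, in percent of the substrate charged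
- concentration of dissolved gas in solution at 4.0 min, in percent of saturation
- the change that raises the amount of target at 8.0 min, in percent of the substrate charged most ("none" if none brings more than 2 percentage points) (south / north / none)
- amount of target at 8.0 min, in percent of the substrate charged, after north

In powers of ten, you add the two logarithms and get 0.623. North adds 0.301 to that logarithm, while south leaves it unchanged, since the transfer coefficient is not in the ratio. Into a solution kept empty, the gas transfer can deliver 362% of the charge by 8.0 min, more than the charge, but that is a total over the run, not a speed. For a hand estimate I make two simplifications: I let the ratio stand from the start, although none of the gas is dissolved then, and I leave out the dormant form.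

Now take two ways to the target. The first uses the ratio with nothing lost: substrate and target split so that target is 80.8% of the charge. The second lets the side reaction eat the pool of substrate plus target, two units per event, as a second-order loss. Its dimensionless size over the run is 1.04, which leaves 49.1% of the charge in the pool and 39.7% as target.

The two ways part, and the first one cheats: with the other concentrations as charged, target has a half-life of 1.7 min by the side reaction, shorter than the 8.0 min of the run. So I commit to the second. For north, the ratio becomes 8.40, the split 89.4%, the loss 0.635, and the target 54.6%.

The forecast gives 36% (32% to 40%), below my figure, with saturation at 104% (100% to 108%), north as best, and 49% (44% to 54%) after it, also below mine. Its ground for the choice is that “doubling saturation shifts the equilibrium towards target and starves the side reaction of free substrate”.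

The simulation gives 35.0%, saturation 86.3%, and north as best, which gains 12 percentage points against 1.2 points for south, reaching 47.2%. In the flask, dissolved gas stood at 13.1% of saturation at 0.800 min, and half of the side reaction's turnover was done by 2.25 min, before the gas reached 86.3% at 4.0 min. At 8.00 min the flask holds target 35.0% over substrate 8.17%, a ratio of 4.28, close to the hold ratio. The flask charged with 8.0 mM of substrate reads target 50.6% over substrate 11.9% at 8.00 min, a ratio of 4.25, with side product at 27.0%.

The constants used here stand for no real mixture; the flask was simulated.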